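Ring B of the pterocarpan is disconnected at its two C–C bonds, C6–C6a and C11a–C11b, which flank the C6a–C11a bond; the latter is the C2=C3 bond of a benzofuran that already carries rings C and D with both prenyl-type units. A ring-A aryl bromide bearing an ortho OCH2SnBu3 group supplies the four-atom unit C11b–C4a–O5–C6. One palladium-catalysed, ligand-controlled dearomative annulation adds this unit syn across the benzofuran C2=C3 bond, closing ring B and setting the cis-(6aR,11aR) stereocentres in the last step, without protecting groups. The benzofuran arises from 2,4,5-trihydroxybenzaldehyde by a tandem double Claisen rearrangement.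

Key step: step 9

Remarks:
- Pterocarpan numbering is used for 13: O5, C6 (OCH2), C6a, ring D C6b–C10a, O11, C11a (OCH), C11b (ring-A carbon on C11a).
- Catalyst-bound organopalladium species of step 9 are described in its Why line and carry no compound numbers.
- The ligand antipode that leads to the (6aR,11aR) series cannot be predicted and has to be fixed by a first experiment.

Step 1
Reactants: 1 4-bromobenzene-1,3-diol (4-bromoresorcinol)
Product: 2 4-bromo-6-(3-methylbut-2-en-1-yl)benzene-1,3-diol
Conditions: 2-methylbut-3-en-2-ol (1.2 equiv), BF3·OEt2 (0.3 equiv), 1,4-dioxane, rt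
Reagents that add atoms: 2-methylbut-3-en-2-ol, CC(C)(O)C=C
Why: Friedel–Crafts prenylation via the dimethylallyl cation should take C6, the only unhindered position activated by both hydroxyls (C2 lies between the two hydroxyls and C5 is meta to both).

Step 2
Reactants: 2 4-bromo-6-(3-methylbut-2-en-1-yl)benzene-1,3-diol
Product: 3 4-bromo-2-(3-methylbut-2-en-1-yl)-5-[(tributylstannyl)methoxy]phenol
Conditions: Bu3SnCH2I (1.0 equiv), K2CO3 (1.0 equiv), DMF, rt
Reagents that add atoms: tributyl(iodomethyl)stannane, CCCC[Sn](CCCC)(CCCC)CI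
Why: Williamson etherification under mono-deprotonation: the hydroxyl ortho to bromine is the more acidic, so it should be ionised and alkylated in preference to the one next to the prenyl group.

Step 3
Reactants: 4 2,4,5-trihydroxybenzaldehyde
Product: 5 2,5-dihydroxy-4-[(2-methylbut-3-yn-2-yl)oxy]benzaldehyde
Conditions: 3-chloro-3-methylbut-1-yne (1.1 equiv), DBU (1.1 equiv), CuCl2 (1 mol%), MeCN, 0 °C, argon
Reagents that add atoms: 3-chloro-3-methylbut-1-yne, CC(C)(Cl)C#C
Why: Copper-catalysed propargylic etherification (Williamson type) of the most acidic phenol, the 4-OH para to the formyl group; the 2-OH is hydrogen-bonded to the aldehyde and the 5-OH is less acidic.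

Step 4
Reactants: 5 2,5-dihydroxy-4-[(2-methylbut-3-yn-2-yl)oxy]benzaldehyde
Product: 6 2,5-dihydroxy-4-[(2-methylbut-3-en-2-yl)oxy]benzaldehyde
Conditions: H2 (1 atm), Pd/CaCO3 poisoned with Pb(OAc)2 (Lindlar catalyst), quinoline, EtOAc, rt
Reagents that add atoms: none
Why: Lindlar semi-hydrogenation reduces the terminal alkyne to the vinyl group and stops there, leaving aldehyde and phenols untouched.

Step 5
Reactants: 6 2,5-dihydroxy-4-[(2-methylbut-3-en-2-yl)oxy]benzaldehyde
Product: 7 2-hydroxy-4-[(2-methylbut-3-en-2-yl)oxy]-5-[(2-methylbut-3-yn-2-yl)oxy]benzaldehyde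
Conditions: 3-chloro-3-methylbut-1-yne (1.2 equiv), DBU (1.2 equiv), CuCl2 (1 mol%), MeCN, 0 °C, argon
Reagents that add atoms: 3-chloro-3-methylbut-1-yne, CC(C)(Cl)C#C
Why: The same copper-catalysed propargylic etherification should take the 5-OH, because the 2-OH is chelated to the aldehyde, as in the selective 5-O-alkylation of 2,5-dihydroxybenzaldehydes.

Step 6
Reactants: 7 2-hydroxy-4-[(2-methylbut-3-en-2-yl)oxy]-5-[(2-methylbut-3-yn-2-yl)oxy]benzaldehyde
Product: 9 6-[(2-methylbut-3-en-2-yl)oxy]-5-[(2-methylbut-3-yn-2-yl)oxy]-2,3-dihydro-1-benzofuran-3-ol (racemic), via epoxide 8 (not isolated)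
Conditions: Me3S+ I− (1.2 equiv), NaH (2.2 equiv), DMSO/THF, 0 °C to rt; aqueous work-up
Reagents that add atoms: trimethylsulfonium iodide, C[S+](C)C.[I-]
Why: Corey–Chaykovsky methylene transfer to the aldehyde gives the epoxide, which the ortho phenoxide opens at its CH2 terminus to close the dihydrofuran ring; the C3 stereocentre is formed racemic and is erased in step 7.

Step 7
Reactants: 9 6-[(2-methylbut-3-en-2-yl)oxy]-5-[(2-methylbut-3-yn-2-yl)oxy]-2,3-dihydro-1-benzofuran-3-ol
Product: 10 6-[(2-methylbut-3-en-2-yl)oxy]-5-[(2-methylbut-3-yn-2-yl)oxy]-1-benzofuran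
Conditions: pyridinium p-toluenesulfonate (10 mol%), 4 Å molecular sieves, toluene, 50 °C
Reagents that add atoms: none
Why: Acid-catalysed E1 dehydration: the benzylic cation is stabilised by the para 6-alkoxy group and the ring oxygen, so a pyridinium acid should suffice and spare the tertiary ethers, and loss of the C2 proton gives the aromatic furan.

Step 8
Reactants: 10 6-[(2-methylbut-3-en-2-yl)oxy]-5-[(2-methylbut-3-yn-2-yl)oxy]-1-benzofuran
Product: 12 7,7-dimethyl-4-(3-methylbut-2-en-1-yl)-7H-furo[3,2-f]chromen-5-ol, via propargyl ether phenol 11 (not isolated)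
Conditions: N,N-diethylaniline, 190 °C, argon
Reagents that add atoms: none
Why: Two aromatic Claisen rearrangements in one heating: the 6-O-(1,1-dimethylallyl) group can only move to C7 (C5 carries oxygen) and gives the prenyl phenol 11, and the 5-O-propargyl group can only move to C4, the allenyl phenol then closing to the 2,2-dimethyl-2H-pyran by 1,5-H shift and oxa-6π electrocyclisation.

Step 9
Reactants: 3 4-bromo-2-(3-methylbut-2-en-1-yl)-5-[(tributylstannyl)methoxy]phenol (1.3 equiv); 12 7,7-dimethyl-4-(3-methylbut-2-en-1-yl)-7H-furo[3,2-f]chromen-5-ol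
Product: 13 Lespecyrtin E3, the (6aR,11aR)-cis-pterocarpan with 3-OH and 2-prenyl on ring A and with 9-OH, 10-prenyl and a 2,2-dimethyl-2H-pyran fused at C7–C8 (pyran O on C8) on ring D
Conditions: Pd2(dba)3 (5 mol%), SEGPHOS (12 mol%, enantiomer giving (6aR,11aR)-13), toluene, 90 °C, argon
Reagents that add atoms: none
Why: Proposed new method: zerovalent palladium inserts into the C–Br bond of 3, the arylpalladium adds syn across the C2=C3 bond of benzofuran 12 (aryl to C2, palladium to the benzylic C3, where no syn β-hydrogen is left), the OCH2 group moves from tin to palladium to give a seven-membered palladacycle of divalent palladium, and C(sp3)–C(sp3) reductive elimination releases the product (if tin-to-palladium transfer comes first, a five-membered oxapalladacycle inserts the benzofuran and reaches the same palladacycle). The closest known reaction types are the Heck oxyarylation of 2H-chromenes with 2-halophenols (a Larock-type annulation that builds pterocarpans through the other pair of bonds), dearomative Heck/anion-capture cascades of benzofurans and indoles, and the annulation of (2-halophenoxy)methylstannanes with alkynes through oxapalladacycles. Ring B is closed as a formal [4+2] annulation of the unit C11b–C4a–O5–C6 onto C6a=C11a, the six-membered ring being sealed by reductive elimination at C6–C6a. C11a is set in the enantio-determining migratory insertion, whose face is chosen by the chiral bisphosphine on palladium, and C6a follows from syn insertion and retentive reductive elimination, which allow only the cis-6a,11a fusion. The step needs regioselectivity (aryl to C2), expected from benzylic stabilisation of palladium at C3 and the open C2–H terminus, and chemoselectivity for the benzofuran double bond over the trisubstituted prenyl alkenes and the chromene alkene flanked by the gem-dimethyl carbon, which are too hindered to insert.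

Compound list
1 | 4-bromobenzene-1,3-diol (4-bromoresorcinol) | Oc1ccc(Br)c(O)c1 | starting material
2 | 4-bromo-6-(3-methylbut-2-en-1-yl)benzene-1,3-diol | CC(C)=CCc1cc(Br)c(O)cc1O | intermediate
3 | 4-bromo-2-(3-methylbut-2-en-1-yl)-5-[(tributylstannyl)methoxy]phenol | CC(C)=CCc1cc(Br)c(OC[Sn](CCCC)(CCCC)CCCC)cc1O | intermediate
4 | 2,4,5-trihydroxybenzaldehyde | O=Cc1cc(O)c(O)cc1O | starting material
5 | 2,5-dihydroxy-4-[(2-methylbut-3-yn-2-yl)oxy]benzaldehyde | O=Cc1cc(O)c(OC(C)(C)C#C)cc1O | intermediate
6 | 2,5-dihydroxy-4-[(2-methylbut-3-en-2-yl)oxy]benzaldehyde | O=Cc1cc(O)c(OC(C)(C)C=C)cc1O | intermediate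
7 | 2-hydroxy-4-[(2-methylbut-3-en-2-yl)oxy]-5-[(2-methylbut-3-yn-2-yl)oxy]benzaldehyde | O=Cc1cc(OC(C)(C)C#C)c(OC(C)(C)C=C)cc1O | intermediate
8 | 5-[(2-methylbut-3-en-2-yl)oxy]-4-[(2-methylbut-3-yn-2-yl)oxy]-2-(oxiran-2-yl)phenol (racemic, not isolated) | C1OC1c1cc(OC(C)(C)C#C)c(OC(C)(C)C=C)cc1O | intermediate
9 | 6-[(2-methylbut-3-en-2-yl)oxy]-5-[(2-methylbut-3-yn-2-yl)oxy]-2,3-dihydro-1-benzofuran-3-ol (racemic) | OC1COc2cc(OC(C)(C)C=C)c(OC(C)(C)C#C)cc21 | intermediate
10 | 6-[(2-methylbut-3-en-2-yl)oxy]-5-[(2-methylbut-3-yn-2-yl)oxy]-1-benzofuran | c1coc2cc(OC(C)(C)C=C)c(OC(C)(C)C#C)cc12 | intermediate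
11 | 7-(3-methylbut-2-en-1-yl)-5-[(2-methylbut-3-yn-2-yl)oxy]-1-benzofuran-6-ol (not isolated) | c1coc2c(CC=C(C)C)c(O)c(OC(C)(C)C#C)cc12 | intermediate
12 | 7,7-dimethyl-4-(3-methylbut-2-en-1-yl)-7H-furo[3,2-f]chromen-5-ol (benzofuran with 6-OH, 7-prenyl and a 2,2-dimethyl-2H-pyran fused at C4–C5, pyran O on C5) | c1coc2c(CC=C(C)C)c(O)c3OC(C)(C)C=Cc3c12 | intermediate
13 | Lespecyrtin E3, (6aR,11aR) | CC(C)=CCc1cc2c(cc1O)OC[C@H]1c3c4c(c(O)c(CC=C(C)C)c3O[C@@H]21)OC(C)(C)C=C4 | target

Total step count: 9. Longest linear sequence: 7 steps (steps 3 to 8, then step 9).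

Steps most likely to fail

1. Step 9 (Proposed new method). Insertion of the hindered, electron-rich benzofuran may be too slow, so that tin-to-palladium transfer between two molecules of 3 (oligomeric benzyl aryl ethers) or protodestannylation takes over. The insertion may also show poor facial discrimination, and slow alkyl–alkyl reductive elimination may end in protodepalladation. Fallback by known reactions (Noyori-type asymmetric transfer hydrogenation of an isoflavone with dynamic kinetic resolution, then acid-mediated closure of ring C); it sets out from 2 and from 7 and comes back at 13.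
 - Compound 2 would be protected with MOMCl/i-Pr2NEt as the bis(methoxymethyl) ether F1. Bromine–lithium exchange (n-BuLi, THF, −78 °C) and DMF quench would give the benzaldehyde F2.
 - Aldehyde 7 would be heated as in step 8 to the rearranged chromene-carbaldehyde F3, protected (MOMCl, NaH) as the bis(methoxymethyl) ether F4, and condensed with TsNHNH2 to the tosylhydrazone F5.
 - Base-mediated coupling of F5 with F2 (K2CO3, 1,4-dioxane, 110 °C; aryldiazomethane addition to the aldehyde and 1,2-hydride shift) should give the deoxybenzoin F6.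
 - Brief acid treatment (cat. HCl, MeOH, rt) should free the hydrogen-bonded hydroxyl ortho to the ketone to give the phenol F7. Me2NCH(OMe)2 (toluene, 100 °C) should then close the isoflavone F8.
 - Transfer hydrogenation with RuCl(p-cymene)[(R,R)-TsDPEN] (antipode chosen for the 3R,4R series) and HCO2H/Et3N should reduce C=C and C=O with dynamic kinetic resolution at C3 to the cis-(3R,4R)-isoflavan-4-ol F9.
 - HCl/MeOH would remove the three MOM groups and close ring C through the benzylic cation, which can only give the cis fusion, to reach 13.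

2. Step 8. The tertiary allyl group may be lost as isoprene before it migrates, and the electron-rich phenol may decompose while the slower propargyl rearrangement is still running. Fallback (sets out from 10, comes back at 12): the two events would be separated and the pyran closed by a different reaction type. Ph3PAuNTf2 (2 mol%, CH2Cl2, rt) should cyclise the aryl propargyl ether by 6-endo-dig hydroarylation at C4 to the chromene F10, with the dimethylallyl ether intact. Eu(fod)3 (10 mol%, CHCl3, 60 °C) would then promote the Claisen shift to C7 and give 12.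

3. Step 1. The cationic prenylation may show poor positional selectivity (C2 against C6, double alkylation), and the acid may cyclise the product onto its own prenyl group to a chroman. Fallback (sets out from 1, comes back at 2): ICl (Et2O, 0 °C) should iodinate C6 to give 4-bromo-6-iodobenzene-1,3-diol F11. Suzuki–Miyaura coupling at the C–I bond with 2-(3-methylbut-2-en-1-yl)-4,4,5,5-tetramethyl-1,3,2-dioxaborolane, PdCl2(IPent)(3-chloropyridine), KOH, THF, 65 °C, would attach the prenyl group through its CH2 terminus and leave the C–Br bond for step 9, giving 2.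

Further compounds
F1 | step 9 | 1-bromo-2,4-bis(methoxymethoxy)-5-(3-methylbut-2-en-1-yl)benzene | CC(C)=CCc1cc(Br)c(OCOC)cc1OCOC
F2 | step 9 | 2,4-bis(methoxymethoxy)-5-(3-methylbut-2-en-1-yl)benzaldehyde | CC(C)=CCc1cc(C=O)c(OCOC)cc1OCOC
F3 | step 9 | 6,8-dihydroxy-2,2-dimethyl-7-(3-methylbut-2-en-1-yl)-2H-chromene-5-carbaldehyde | O=Cc1c(O)c(CC=C(C)C)c(O)c2OC(C)(C)C=Cc12
F4 | step 9 | 6,8-bis(methoxymethoxy)-2,2-dimethyl-7-(3-methylbut-2-en-1-yl)-2H-chromene-5-carbaldehyde | O=Cc1c(OCOC)c(CC=C(C)C)c(OCOC)c2OC(C)(C)C=Cc12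
F5 | step 9 | 4-methylbenzenesulfonohydrazone (tosylhydrazone) of F4 | Cc1ccc(cc1)S(=O)(=O)NN=Cc1c(OCOC)c(CC=C(C)C)c(OCOC)c2OC(C)(C)C=Cc12
F6 | step 9 | 1-[2,4-bis(methoxymethoxy)-5-(3-methylbut-2-en-1-yl)phenyl]-2-[6,8-bis(methoxymethoxy)-2,2-dimethyl-7-(3-methylbut-2-en-1-yl)-2H-chromen-5-yl]ethan-1-one | CC(C)=CCc1cc(C(=O)Cc2c(OCOC)c(CC=C(C)C)c(OCOC)c3OC(C)(C)C=Cc23)c(OCOC)cc1OCOC
F7 | step 9 | 1-[2-hydroxy-4-(methoxymethoxy)-5-(3-methylbut-2-en-1-yl)phenyl]-2-[6,8-bis(methoxymethoxy)-2,2-dimethyl-7-(3-methylbut-2-en-1-yl)-2H-chromen-5-yl]ethan-1-one | CC(C)=CCc1cc(C(=O)Cc2c(OCOC)c(CC=C(C)C)c(OCOC)c3OC(C)(C)C=Cc23)c(O)cc1OCOC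
F8 | step 9 | 3-[6,8-bis(methoxymethoxy)-2,2-dimethyl-7-(3-methylbut-2-en-1-yl)-2H-chromen-5-yl]-7-(methoxymethoxy)-6-(3-methylbut-2-en-1-yl)-4H-chromen-4-one | O=c1c(-c2c(OCOC)c(CC=C(C)C)c(OCOC)c3OC(C)(C)C=Cc23)coc2cc(OCOC)c(CC=C(C)C)cc12
F9 | step 9 | (3R,4R)-3-[6,8-bis(methoxymethoxy)-2,2-dimethyl-7-(3-methylbut-2-en-1-yl)-2H-chromen-5-yl]-7-(methoxymethoxy)-6-(3-methylbut-2-en-1-yl)chroman-4-ol | CC(C)=CCc1cc2c(cc1OCOC)OC[C@@H](c1c(OCOC)c(CC=C(C)C)c(OCOC)c3OC(C)(C)C=Cc13)[C@H]2O
F10 | step 8 | 7,7-dimethyl-5-[(2-methylbut-3-en-2-yl)oxy]-7H-furo[3,2-f]chromene | c1coc2cc(OC(C)(C)C=C)c3OC(C)(C)C=Cc3c12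
F11 | step 1 | 4-bromo-6-iodobenzene-1,3-diol | Oc1cc(O)c(Br)cc1I
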